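Retrosynthesis: cut the C8–prenyl bond (back to an aryl bromide), raise C2 to the lactone level, cut C3–C4 (back to an aryl aryldiazoacetate), then cut the O1–C2 ester into a ring B arylacetic acid and a ring A phenol.
Forward: the chromene ring of ring B is made first (step 1), ring A is prepared as a 2-bromo-6-methylphenol, the halves are joined as an ester, and the pyranone ring closes in step 10 when a rhodium carbene at C3 inserts into a C–H bond of the ring A methyl group that becomes C4; the lactone is then reduced and the O1–C2 ether re-closed (steps 11 and 12).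
Enabling feature: C3 carries ring B and adjoins C2, so at the lactone level it is a donor/acceptor carbene carbon, while C4 is a benzylic carbon of ring A ortho to O1 and para to the C7 oxygen, so its C–H bonds are electron-rich and lie within reach of the O1–C2 tether.
Stereochemistry: C3 (R), the only stereocentre, is set in step 10 by the chiral dirhodium catalyst and is not touched afterwards.
Helpers and their removal: C2=O (steps 11 and 12), Br at C8, which blocks that position in step 10 and then becomes the prenyl group (step 13), MOM on O7 and TBS on O2' (step 14).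

Key step: step 10

Remark: chroman numbering is used for the target (O1, C2, C3, C4, C4a to C8a; ring A is the benzo ring, ring B the chromene-bearing aryl group with primed locants); the sense of induction of Rh2(PTAD)4 for this tether is read from the first run, and whichever antipode delivers (R)-15 is to be used.

Step 1
Reactants: 1 2,4-dihydroxybenzaldehyde; 2 3-methylbut-2-enal
Product: 3 5-hydroxy-2,2-dimethyl-2H-chromene-6-carbaldehyde
Conditions: Ca(OH)2, MeOH, rt
Reagents that add atoms: none
Why: Chromenylation of a resorcinol by an enal (condensation at C3 of 1, loss of water to an ortho-quinone methide, oxa-6π electrocyclisation); the C2 hydroxyl is held in a hydrogen bond to the aldehyde, so the pyran oxygen should come from the C4 hydroxyl.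

Step 2
Reactants: 3 5-hydroxy-2,2-dimethyl-2H-chromene-6-carbaldehyde
Product: 4 5-[(tert-butyldimethylsilyl)oxy]-2,2-dimethyl-2H-chromene-6-carbaldehyde
Conditions: TBSCl, imidazole, DMF, rt
Reagents that add atoms: tert-butyldimethylsilyl chloride, CC(C)(C)[Si](C)(C)Cl
Why: Standard silylation of a phenol; a silyl ether is chosen because it offers the carbene of step 10 no C–H bond next to oxygen.

Step 3
Reactants: 4 5-[(tert-butyldimethylsilyl)oxy]-2,2-dimethyl-2H-chromene-6-carbaldehyde
Product: 5 tert-butyl{[6-(2-methoxyethenyl)-2,2-dimethyl-2H-chromen-5-yl]oxy}dimethylsilane (E/Z mixture)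
Conditions: Ph3P(CH2OMe)Cl, KN(SiMe3)2, THF, 0 °C; then 4, 0 °C to rt
Reagents that add atoms: (methoxymethyl)triphenylphosphonium chloride, COC[P+](c1ccccc1)(c1ccccc1)c1ccccc1.[Cl-]
Why: Wittig reaction with the methoxymethylene ylide adds the carbon that becomes C2; the alkene geometry is irrelevant because both isomers hydrolyse to the same aldehyde.

Step 4
Reactants: 5 tert-butyl{[6-(2-methoxyethenyl)-2,2-dimethyl-2H-chromen-5-yl]oxy}dimethylsilane
Product: 7 {5-[(tert-butyldimethylsilyl)oxy]-2,2-dimethyl-2H-chromen-6-yl}acetic acid, via arylacetaldehyde 6 (not isolated)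
Conditions: 1 M aq HCl, THF, rt; then NaClO2, NaH2PO4, 2-methyl-2-butene, t-BuOH/H2O, 0 °C to rt
Reagents that add atoms: water, O; NaClO2 (sodium chlorite), [Na+].[O-]Cl=O
Why: Acid hydrolysis of the enol ether followed by Pinnick oxidation, which should spare the chromene alkene because 2-methyl-2-butene scavenges the hypochlorous acid.

Step 5
Reactants: 8 2-bromobenzene-1,3-diol
Product: 9 3-bromo-2,4-dihydroxybenzaldehyde
Conditions: POCl3, DMF, MeCN, 0 °C to rt; then H2O, 50 °C
Reagents that add atoms: N,N-dimethylformamide, CN(C)C=O; water, O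
Why: Vilsmeier–Haack formylation of a resorcinol para to one hydroxyl and ortho to the other; 8 is symmetric, so only one mono-aldehyde can form, and the new carbon becomes C4.

Step 6
Reactants: 9 3-bromo-2,4-dihydroxybenzaldehyde
Product: 10 3-bromo-2-hydroxy-4-(methoxymethoxy)benzaldehyde
Conditions: MOMCl, K2CO3, acetone, rt
Reagents that add atoms: chloromethyl methyl ether, COCCl
Why: Williamson etherification; the C2 hydroxyl is deactivated by its hydrogen bond to the aldehyde, so the C4 hydroxyl (the future O7) should react selectively.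

Step 7
Reactants: 10 3-bromo-2-hydroxy-4-(methoxymethoxy)benzaldehyde
Product: 12 2-bromo-3-(methoxymethoxy)-6-methylphenol, via aryl ethyl carbonate 11 (not isolated)
Conditions: ClCO2Et, Et3N, THF, 0 °C; then NaBH4, H2O, 0 °C to rt
Reagents that add atoms: none
Why: Reduction of an ortho-acylphenol to an ortho-alkylphenol through its carbonate: borohydride reduces the aldehyde, the carbonate shifts to the benzylic oxygen and leaves, and the resulting ortho-quinone methide is reduced to the methyl group.

Step 8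
Reactants: 7 {5-[(tert-butyldimethylsilyl)oxy]-2,2-dimethyl-2H-chromen-6-yl}acetic acid; 12 2-bromo-3-(methoxymethoxy)-6-methylphenol
Product: 13 2-bromo-3-(methoxymethoxy)-6-methylphenyl {5-[(tert-butyldimethylsilyl)oxy]-2,2-dimethyl-2H-chromen-6-yl}acetate
Conditions: DCC, DMAP (cat.), CH2Cl2, 0 °C to rt
Reagents that add atoms: none
Why: Steglich esterification tolerates the hindered 2,6-disubstituted phenol and installs the O1–C2 tether.

Step 9
Reactants: 13 2-bromo-3-(methoxymethoxy)-6-methylphenyl {5-[(tert-butyldimethylsilyl)oxy]-2,2-dimethyl-2H-chromen-6-yl}acetate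
Product: 14 2-bromo-3-(methoxymethoxy)-6-methylphenyl {5-[(tert-butyldimethylsilyl)oxy]-2,2-dimethyl-2H-chromen-6-yl}(diazo)acetate
Conditions: p-ABSA, DBU, MeCN, 0 °C to rt
Reagents that add atoms: 4-acetamidobenzenesulfonyl azide, CC(=O)Nc1ccc(cc1)S(=O)(=O)N=[N+]=[N-]
Why: Regitz diazo transfer to the methylene group that is activated by both the aryl group and the aryl ester.

Step 10
Reactants: 14 2-bromo-3-(methoxymethoxy)-6-methylphenyl {5-[(tert-butyldimethylsilyl)oxy]-2,2-dimethyl-2H-chromen-6-yl}(diazo)acetate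
Product: 15 (3R)-8-bromo-3-{5-[(tert-butyldimethylsilyl)oxy]-2,2-dimethyl-2H-chromen-6-yl}-7-(methoxymethoxy)-3,4-dihydro-2H-chromen-2-one
Conditions: Rh2(PTAD)4 (1 mol %, the antipode that furnishes (R)-15), PhCF3, 4 Å MS, 40 °C, slow addition of 14 (final 0.01 M)
Reagents that add atoms: none
Why: Proposed new method: Rh2(PTAD)4 takes N2 out of 14 to give a rhodium-bound donor/acceptor carbene at C3 (donor: ring B; acceptor: the ester carbonyl C2), which in the s-cis rotamer of the ester lies over the ortho-methyl group of ring A and inserts into one of its C–H bonds through a concerted, asynchronous, hydride-transfer-like three-centre transition state, so that the C3–C4 bond forms and the metal is released. The closest known reaction type is the enantioselective intramolecular insertion of aryldiazoacetate-derived rhodium carbenes into benzylic C–H bonds (dihydrobenzofuran and lactone formation) and their intermolecular insertion into the methyl group of para-alkoxytoluenes; the reach through an aryl ester tether to an ortho-methyl group is the part that is argued here and not shown. The six-membered lactone closes by 1,6-insertion (ring atoms C3, C2, O1, C8a, C4a, C4), helped by the fact that the methyl C–H bonds are benzylic and para to the C7 oxygen, which stabilises the positive charge that builds at C4. The C3 stereocentre is set by the chiral carboxylate ligands, which shield one face of the carbene while the C–H bond approaches; the enantiomer of the catalyst is chosen to give (R)-15. The step needs site selectivity, and the substrate secures it: bromine occupies C8, the only other position ortho to O1, so aromatic substitution to a benzofuranone is shut off, the 2'-oxygen carries a silyl group that has no C–H bond next to oxygen, the prenyl group is not yet present, and the chromene alkene of ring B cannot reach the carbene within the molecule, while slow addition at high dilution holds back its intermolecular cyclopropanation. The neutral conditions leave the enolisable C3–H of the new α-aryl lactone untouched.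

Step 11
Reactants: 15 (3R)-8-bromo-3-{5-[(tert-butyldimethylsilyl)oxy]-2,2-dimethyl-2H-chromen-6-yl}-7-(methoxymethoxy)-3,4-dihydro-2H-chromen-2-one
Product: 16 2-bromo-6-[(2R)-2-{5-[(tert-butyldimethylsilyl)oxy]-2,2-dimethyl-2H-chromen-6-yl}-3-hydroxypropyl]-3-(methoxymethoxy)phenol
Conditions: LiBH4, THF, 0 °C
Reagents that add atoms: none
Why: Borohydride reduction of the aryl lactone to phenol and primary alcohol should outrun enolisation at C3; a route through the lactol and an oxocarbenium ion is avoided because that ion could lose the C3 proton.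

Step 12
Reactants: 16 2-bromo-6-[(2R)-2-{5-[(tert-butyldimethylsilyl)oxy]-2,2-dimethyl-2H-chromen-6-yl}-3-hydroxypropyl]-3-(methoxymethoxy)phenol
Product: 17 (3R)-8-bromo-3-{5-[(tert-butyldimethylsilyl)oxy]-2,2-dimethyl-2H-chromen-6-yl}-7-(methoxymethoxy)-3,4-dihydro-2H-chromene
Conditions: PPh3, DIAD, THF, 0 °C to rt
Reagents that add atoms: none
Why: Intramolecular Mitsunobu etherification of the acidic phenol by the primary alcohol re-forms the O1–C2 bond at the ether level without touching C3.

Step 13
Reactants: 17 (3R)-8-bromo-3-{5-[(tert-butyldimethylsilyl)oxy]-2,2-dimethyl-2H-chromen-6-yl}-7-(methoxymethoxy)-3,4-dihydro-2H-chromene; 18 1-bromo-3-methylbut-2-ene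
Product: 20 (3R)-3-{5-[(tert-butyldimethylsilyl)oxy]-2,2-dimethyl-2H-chromen-6-yl}-7-(methoxymethoxy)-8-(3-methylbut-2-en-1-yl)-3,4-dihydro-2H-chromene, via aryllithium 19 (not isolated)
Conditions: n-BuLi, THF, −78 °C; then CuBr·SMe2 (10 mol %), 18, −78 to 0 °C
Reagents that add atoms: none
Why: Bromine–lithium exchange gives an aryllithium flanked by two oxygens, which under copper catalysis should be alkylated at the primary end of prenyl bromide (SN2 over SN2′).

Step 14
Reactants: 20 (3R)-3-{5-[(tert-butyldimethylsilyl)oxy]-2,2-dimethyl-2H-chromen-6-yl}-7-(methoxymethoxy)-8-(3-methylbut-2-en-1-yl)-3,4-dihydro-2H-chromene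
Product: 22 (3R)-3-(5-hydroxy-2,2-dimethyl-2H-chromen-6-yl)-8-(3-methylbut-2-en-1-yl)-3,4-dihydro-2H-chromen-7-ol, via monophenol 21 (not isolated)
Conditions: TBAF, THF, 0 °C; then HCl, MeOH, rt
Reagents that add atoms: none
Why: Fluoride cleaves the aryl silyl ether and mild methanolic acid cleaves the methoxymethyl acetal, conditions under which ortho-prenylphenols and 2,2-dimethylchromenes are generally stable.

Compound list
1 | 2,4-dihydroxybenzaldehyde | O=Cc1ccc(O)cc1O | starting material
2 | 3-methylbut-2-enal | CC(C)=CC=O | starting material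
3 | 5-hydroxy-2,2-dimethyl-2H-chromene-6-carbaldehyde | CC1(C)C=Cc2c(O)c(C=O)ccc2O1 | intermediate
4 | 5-[(tert-butyldimethylsilyl)oxy]-2,2-dimethyl-2H-chromene-6-carbaldehyde | CC1(C)C=Cc2c(O[Si](C)(C)C(C)(C)C)c(C=O)ccc2O1 | intermediate
5 | tert-butyl{[6-(2-methoxyethenyl)-2,2-dimethyl-2H-chromen-5-yl]oxy}dimethylsilane (E/Z mixture) | COC=Cc1ccc2OC(C)(C)C=Cc2c1O[Si](C)(C)C(C)(C)C | intermediate
6 | {5-[(tert-butyldimethylsilyl)oxy]-2,2-dimethyl-2H-chromen-6-yl}acetaldehyde (formed in the flask, not isolated) | O=CCc1ccc2OC(C)(C)C=Cc2c1O[Si](C)(C)C(C)(C)C | intermediate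
7 | {5-[(tert-butyldimethylsilyl)oxy]-2,2-dimethyl-2H-chromen-6-yl}acetic acid | OC(=O)Cc1ccc2OC(C)(C)C=Cc2c1O[Si](C)(C)C(C)(C)C | intermediate
8 | 2-bromobenzene-1,3-diol (2-bromoresorcinol) | Oc1cccc(O)c1Br | starting material
9 | 3-bromo-2,4-dihydroxybenzaldehyde | O=Cc1ccc(O)c(Br)c1O | intermediate
10 | 3-bromo-2-hydroxy-4-(methoxymethoxy)benzaldehyde | COCOc1ccc(C=O)c(O)c1Br | intermediate
11 | 2-bromo-6-formyl-3-(methoxymethoxy)phenyl ethyl carbonate (formed in the flask, not isolated) | CCOC(=O)Oc1c(C=O)ccc(OCOC)c1Br | intermediate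
12 | 2-bromo-3-(methoxymethoxy)-6-methylphenol | COCOc1ccc(C)c(O)c1Br | intermediate
13 | 2-bromo-3-(methoxymethoxy)-6-methylphenyl {5-[(tert-butyldimethylsilyl)oxy]-2,2-dimethyl-2H-chromen-6-yl}acetate | COCOc1ccc(C)c(OC(=O)Cc2ccc3OC(C)(C)C=Cc3c2O[Si](C)(C)C(C)(C)C)c1Br | intermediate
14 | 2-bromo-3-(methoxymethoxy)-6-methylphenyl {5-[(tert-butyldimethylsilyl)oxy]-2,2-dimethyl-2H-chromen-6-yl}(diazo)acetate | COCOc1ccc(C)c(OC(=O)C(=[N+]=[N-])c2ccc3OC(C)(C)C=Cc3c2O[Si](C)(C)C(C)(C)C)c1Br | intermediate
15 | (3R)-8-bromo-3-{5-[(tert-butyldimethylsilyl)oxy]-2,2-dimethyl-2H-chromen-6-yl}-7-(methoxymethoxy)-3,4-dihydro-2H-chromen-2-one | COCOc1ccc2C[C@H](c3ccc4OC(C)(C)C=Cc4c3O[Si](C)(C)C(C)(C)C)C(=O)Oc2c1Br | intermediate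
16 | 2-bromo-6-[(2R)-2-{5-[(tert-butyldimethylsilyl)oxy]-2,2-dimethyl-2H-chromen-6-yl}-3-hydroxypropyl]-3-(methoxymethoxy)phenol | COCOc1ccc(C[C@@H](CO)c2ccc3OC(C)(C)C=Cc3c2O[Si](C)(C)C(C)(C)C)c(O)c1Br | intermediate
17 | (3R)-8-bromo-3-{5-[(tert-butyldimethylsilyl)oxy]-2,2-dimethyl-2H-chromen-6-yl}-7-(methoxymethoxy)-3,4-dihydro-2H-chromene | COCOc1ccc2C[C@H](c3ccc4OC(C)(C)C=Cc4c3O[Si](C)(C)C(C)(C)C)COc2c1Br | intermediate
18 | 1-bromo-3-methylbut-2-ene (prenyl bromide) | CC(C)=CCBr | starting material
19 | [(3R)-3-{5-[(tert-butyldimethylsilyl)oxy]-2,2-dimethyl-2H-chromen-6-yl}-7-(methoxymethoxy)-3,4-dihydro-2H-chromen-8-yl]lithium (formed in the flask, not isolated) | COCOc1ccc2C[C@H](c3ccc4OC(C)(C)C=Cc4c3O[Si](C)(C)C(C)(C)C)COc2c1[Li] | intermediate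
20 | (3R)-3-{5-[(tert-butyldimethylsilyl)oxy]-2,2-dimethyl-2H-chromen-6-yl}-7-(methoxymethoxy)-8-(3-methylbut-2-en-1-yl)-3,4-dihydro-2H-chromene | COCOc1ccc2C[C@H](c3ccc4OC(C)(C)C=Cc4c3O[Si](C)(C)C(C)(C)C)COc2c1CC=C(C)C | intermediate
21 | 6-[(3R)-7-(methoxymethoxy)-8-(3-methylbut-2-en-1-yl)-3,4-dihydro-2H-chromen-3-yl]-2,2-dimethyl-2H-chromen-5-ol (formed in the flask, not isolated) | COCOc1ccc2C[C@H](c3ccc4OC(C)(C)C=Cc4c3O)COc2c1CC=C(C)C | intermediate
22 | (3R)-3-(5-hydroxy-2,2-dimethyl-2H-chromen-6-yl)-8-(3-methylbut-2-en-1-yl)-3,4-dihydro-2H-chromen-7-ol | CC(C)=CCc1c(O)ccc2c1OC[C@@H](c1ccc3c(c1O)C=CC(C)(C)O3)C2 | target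

Total step count: 14.
Longest linear sequence: 11 steps (steps 1 to 4 and 8 to 14, from 2,4-dihydroxybenzaldehyde).

Steps most likely to fail

Step 10 (carbene C–H insertion, the step that carries the label). What may go wrong: the carbene may be used up by intermolecular cyclopropanation of the chromene alkene or by dimer formation before the s-cis ester rotamer brings it to the methyl group, and the facial selectivity at C3 may be poor. The fallback uses known chemistry, sets out from 7 and 10 and returns to the route at 16. The C3–C4 bond is made by auxiliary-controlled enolate alkylation of an N-acyl oxazolidinone (Evans alkylation), and the ring is closed afterwards by the Mitsunobu reaction of step 12.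
- Aldehyde 10 is O-allylated (allyl bromide, K2CO3, DMF) to 2-(allyloxy)-3-bromo-4-(methoxymethoxy)benzaldehyde F1.
- F1 is reduced (NaBH4, MeOH) to [2-(allyloxy)-3-bromo-4-(methoxymethoxy)phenyl]methanol F2.
- F2 is converted (CBr4, PPh3, CH2Cl2) into 2-(allyloxy)-3-bromo-1-(bromomethyl)-4-(methoxymethoxy)benzene F3.
- Acid 7 is joined to (R)-4-benzyl-1,3-oxazolidin-2-one through its mixed pivalic anhydride (t-BuCOCl, Et3N; then the lithiated oxazolidinone) to give (4R)-4-benzyl-3-({5-[(tert-butyldimethylsilyl)oxy]-2,2-dimethyl-2H-chromen-6-yl}acetyl)-1,3-oxazolidin-2-one F4.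
- The sodium enolate of F4 (NaN(SiMe3)2, THF, −78 °C) should be alkylated by F3 on the face away from the benzyl group to give (4R)-4-benzyl-3-[(2R)-3-[2-(allyloxy)-3-bromo-4-(methoxymethoxy)phenyl]-2-{5-[(tert-butyldimethylsilyl)oxy]-2,2-dimethyl-2H-chromen-6-yl}propanoyl]-1,3-oxazolidin-2-one F5.
- LiBH4 should cleave the auxiliary to give (2R)-3-[2-(allyloxy)-3-bromo-4-(methoxymethoxy)phenyl]-2-{5-[(tert-butyldimethylsilyl)oxy]-2,2-dimethyl-2H-chromen-6-yl}propan-1-ol F6.
- Pd(PPh3)4 and morpholine remove the allyl group to give diol 16.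

Step 14 (final deprotection). What may go wrong: under the acid needed for the methoxymethyl acetal, the freed C7 phenol may add to the neighbouring prenyl alkene (closure to a 2,2-dimethylchroman), or the chromene alkene may be hydrated. The fallback sets out from 17 and returns at 22. The acetal is removed before the prenyl group exists and the end game is run with fluoride only.
- Bromide 17 is deprotected (HCl, MeOH; then TBAF) to (3R)-8-bromo-3-(5-hydroxy-2,2-dimethyl-2H-chromen-6-yl)-3,4-dihydro-2H-chromen-7-ol F7.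
- Both phenols are silylated (TBSCl, imidazole, DMF) to (3R)-8-bromo-7-[(tert-butyldimethylsilyl)oxy]-3-{5-[(tert-butyldimethylsilyl)oxy]-2,2-dimethyl-2H-chromen-6-yl}-3,4-dihydro-2H-chromene F8.
- A Stille coupling with tributyl(3-methylbut-2-en-1-yl)stannane (Pd(PPh3)4, CsF, dioxane, 100 °C) replaces bromine by the prenyl group without an aryllithium, which a neighbouring silyl ether would not tolerate, to give (3R)-7-[(tert-butyldimethylsilyl)oxy]-3-{5-[(tert-butyldimethylsilyl)oxy]-2,2-dimethyl-2H-chromen-6-yl}-8-(3-methylbut-2-en-1-yl)-3,4-dihydro-2H-chromene F9.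
- TBAF then gives 22.

Step 13 (prenylation). What may go wrong: loss of regiocontrol in the allylic substitution, the aryl nucleophile attacking the tertiary end of prenyl bromide (SN2′) to give the 1,1-dimethylallyl isomer. The fallback sets out from 17 and returns at 20.
- The aryllithium from 17 (n-BuLi, THF, −78 °C) is quenched with allyl bromide, whose two ends are equivalent, to give (3R)-3-{5-[(tert-butyldimethylsilyl)oxy]-2,2-dimethyl-2H-chromen-6-yl}-7-(methoxymethoxy)-8-(prop-2-en-1-yl)-3,4-dihydro-2H-chromene F10.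
- Cross-metathesis with 2-methylbut-2-ene (second-generation Grubbs catalyst, CH2Cl2, rt to 40 °C) turns the allyl group into the prenyl group of 20; the 2,2-dimethylchromene alkene is hindered by its quaternary neighbour and should stay out of the metathesis.

Further compounds
F1 | step 10 | 2-(allyloxy)-3-bromo-4-(methoxymethoxy)benzaldehyde | C=CCOc1c(C=O)ccc(OCOC)c1Br
F2 | step 10 | [2-(allyloxy)-3-bromo-4-(methoxymethoxy)phenyl]methanol | C=CCOc1c(CO)ccc(OCOC)c1Br
F3 | step 10 | 2-(allyloxy)-3-bromo-1-(bromomethyl)-4-(methoxymethoxy)benzene | C=CCOc1c(CBr)ccc(OCOC)c1Br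
F4 | step 10 | (4R)-4-benzyl-3-({5-[(tert-butyldimethylsilyl)oxy]-2,2-dimethyl-2H-chromen-6-yl}acetyl)-1,3-oxazolidin-2-one | O=C(Cc1ccc2OC(C)(C)C=Cc2c1O[Si](C)(C)C(C)(C)C)N1[C@H](Cc2ccccc2)COC1=O
F5 | step 10 | (4R)-4-benzyl-3-[(2R)-3-[2-(allyloxy)-3-bromo-4-(methoxymethoxy)phenyl]-2-{5-[(tert-butyldimethylsilyl)oxy]-2,2-dimethyl-2H-chromen-6-yl}propanoyl]-1,3-oxazolidin-2-one | C=CCOc1c(C[C@@H](C(=O)N2[C@H](Cc3ccccc3)COC2=O)c2ccc3OC(C)(C)C=Cc3c2O[Si](C)(C)C(C)(C)C)ccc(OCOC)c1Br
F6 | step 10 | (2R)-3-[2-(allyloxy)-3-bromo-4-(methoxymethoxy)phenyl]-2-{5-[(tert-butyldimethylsilyl)oxy]-2,2-dimethyl-2H-chromen-6-yl}propan-1-ol | C=CCOc1c(C[C@@H](CO)c2ccc3OC(C)(C)C=Cc3c2O[Si](C)(C)C(C)(C)C)ccc(OCOC)c1Br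
F7 | step 14 | (3R)-8-bromo-3-(5-hydroxy-2,2-dimethyl-2H-chromen-6-yl)-3,4-dihydro-2H-chromen-7-ol | Oc1ccc2C[C@H](c3ccc4OC(C)(C)C=Cc4c3O)COc2c1Br
F8 | step 14 | (3R)-8-bromo-7-[(tert-butyldimethylsilyl)oxy]-3-{5-[(tert-butyldimethylsilyl)oxy]-2,2-dimethyl-2H-chromen-6-yl}-3,4-dihydro-2H-chromene | CC(C)(C)[Si](C)(C)Oc1ccc2C[C@H](c3ccc4OC(C)(C)C=Cc4c3O[Si](C)(C)C(C)(C)C)COc2c1Br
F9 | step 14 | (3R)-7-[(tert-butyldimethylsilyl)oxy]-3-{5-[(tert-butyldimethylsilyl)oxy]-2,2-dimethyl-2H-chromen-6-yl}-8-(3-methylbut-2-en-1-yl)-3,4-dihydro-2H-chromene | CC(C)(C)[Si](C)(C)Oc1ccc2C[C@H](c3ccc4OC(C)(C)C=Cc4c3O[Si](C)(C)C(C)(C)C)COc2c1CC=C(C)C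
F10 | step 13 | (3R)-3-{5-[(tert-butyldimethylsilyl)oxy]-2,2-dimethyl-2H-chromen-6-yl}-7-(methoxymethoxy)-8-(prop-2-en-1-yl)-3,4-dihydro-2H-chromene | COCOc1ccc2C[C@H](c3ccc4OC(C)(C)C=Cc4c3O[Si](C)(C)C(C)(C)C)COc2c1CC=C
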